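Slowness was the first thing I looked at in Wednesday's run, when you asked for a quick number and offered your hunch that the hottest flask would win.

| flask | left-handed substrate | right-handed substrate | reagent | free catalyst | racemization catalyst | added ligand | temperature | remark | time |
|---|---|---|---|---|---|---|---|---|---|
| Wednesday's | 0.075 M | 0.075 M | 4 equiv | 0.67 mol% | 0.5 mol% | 1.3 mM | 75 °C | run made earlier |  |
| elm | 0.050 M | 0.050 M | 4.00 equiv | 0.67 mol% | 0.5 mol% | 1.3 mM | 75 °C |  | 10 min |
| maple | 0.050 M | 0.050 M | 4.00 equiv | 0.67 mol% | 0.5 mol% | 1.3 mM | 100 °C |  | 10 min |
| larch | 0.050 M | 0.050 M | 4.00 equiv | 0.67 mol% | 0.5 mol% | 1.3 mM | 50 °C |  | 10 min |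

- Wednesday's (time / s: left-handed product / %): 25.0: 34; 50.0: 42; 80.0: 50; 90.0: 55; 120: 61

(scatter of a reading: 2 percentage points)

- free catalyst is single-handed; left-handed substrate and right-handed substrate are mirror images of each other, charged as a racemate, each of them at the stated concentration
- the earlier runs do not show what temperature does; that part of a forecast is a guess
- no earlier run changes the charge of free catalyst; that part of a forecast is a guess
- no earlier run changes the charge of racemization catalyst; that part of a forecast is a guess

- the flask with the highest amount of left-handed product, in percent of the left-handed substrate and right-handed substrate together charged ("all alike" if they lie within 1.5 percentage points) (elm / maple / larch / all alike)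
- final left-handed product, as a percentage of the left-handed substrate and right-handed substrate together charged, in elm
- final left-handed product, as a percentage of the left-handed substrate and right-handed substrate together charged, in maple
- final left-handed product, as a percentage of the left-handed substrate and right-handed substrate together charged, in larch

The left-handed substrate is half of any racemic charge, yet Wednesday's run read 61 % at 120 s, higher than that, so right-handed substrate had crossed by racemization. I treated the slow tail as pseudo-first-order and named its time the feed time τ, the time in which the unconverted part falls by a factor e. From the second and last readings, with their scatter of 2 percentage points, I got τ = 176 s. Loadings go with the substrate, so at the new charge I stretched it to τ′ = 265 s. Over 10 min at the same temperature, my own reckoning gave elm 89.6 %, lower than the forecast's 92 %. τ says nothing about heat. The forecast gave 98 % for maple and 45 % for larch, named maple and said: “Maple nearly finishes unless the catalyst dies”.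

The flasks gave 73.4 % in elm, 62.9 % in maple and 49.1 % in larch, so elm held the most.

    reagent + free catalyst + left-handed substrate → free catalyst + left-handed product (k = 680 /M²/s, Ea = 40.0 kJ/mol)
    reagent + free catalyst + right-handed substrate → free catalyst + right-handed product (k = 13.0 /M²/s, Ea = 39.0 kJ/mol)
    left-handed substrate + racemization catalyst ⇌ right-handed substrate + racemization catalyst, rate k3*[racemization catalyst]*[left-handed substrate] forward; the back reaction follows from the equilibrium constant (k = 950 /M/s, Ea = 39.0 kJ/mol)
    free catalyst → spent catalyst (k = 0.0160 /s, Ea = 91.0 kJ/mol)
    racemization catalyst + added ligand ⇌ idle complex, settled at all times (K = 5800 /M, ΔH = −70.0 kJ/mol)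
    (constants at 100 °C)

Free catalyst fell by a factor e in 514 s in elm, twice τ′, and in 62.5 s in maple, against 5850 s in larch. That lifetime shortened 93.6-fold from larch to maple, while the step to left-handed product sped up 7.4-fold, and maple still read 62.9 % at 100 min.

On larch read at 25 min, I scaled τ′ by the ratio of free racemization catalyst, 3.12 % in elm to 0.497 % in larch, and by the root of 7.0, the factor of the right-handed path from larch to maple, as an estimate for half that temperature span; racemization has the same activation energy as that path, 39.0 kJ/mol. That made 73.3 min, and from 44.1 % right-handed substrate in larch at 10 min I reckoned 35.9 %. Larch held 35.7 % right-handed substrate at 25 min, with 57.1 % left-handed product.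

(The readings are simulated for substances that don't exist; noise was put on by code.)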